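Start with one multiplication, the loading of initiator on the free monomer, which for every flask here gives a charge c(initiator) of 31.2 mM.

all flasks: free monomer 0.80 M; initiator 3.9 mol%

| flask | transfer agent | temperature | remark | time |
|---|---|---|---|---|
| ochre | 4 mM | 15 °C | run made earlier |  |
| red | 6 mM | 50 °C | run made earlier |  |
| alpha | 8.00 mM | 80 °C |  | 12 h |
| epsilon | 8.00 mM | 40 °C |  | 12 h |
| beta | 8.00 mM | 60 °C |  | 12 h |
| gamma | 8.00 mM | 20 °C |  | 12 h |

| run | time / h | monomer in chains / % | free monomer / % |
|---|---|---|---|
| ochre | 15.0 | 5.2 | 94.5 |
| ochre | 50.0 | 14.2 | 85.8 |
| ochre | 72.0 | 17.3 | 82.6 |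
| ochre | 120 | 22.0 | 77.7 |
| ochre | 192 | 26.9 | 72.9 |
| ochre | 240 | 29.4 | 70.8 |
| ochre | 288 | 30.7 | 69.7 |
| red | 4.00 | 21.6 | 78.4 |
| red | 6.00 | 26.4 | 73.5 |
| red | 8.00 | 30.5 | 69.2 |
| red | 12.0 | 37.1 | 62.9 |
| red | 20.0 | 43.6 | 56.3 |
| red | 40.0 | 52.4 | 48.5 |
| red | 48.0 | 53.4 | 46.0 |

(standard deviation of a reading: 0.3 percentage points)

* the best flask by amount of monomer in chains, in percent of the free monomer charged; "all alike" if 1.5 percentage points covers them all (alpha / epsilon / beta / gamma / all alike)
* amount of monomer in chains at the end, in percent of the free monomer charged, alpha
* amount of monomer in chains at the end, in percent of the free monomer charged, epsilon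
* amount of monomer in chains at the end, in percent of the free monomer charged, beta
* amount of monomer in chains at the end, in percent of the free monomer charged, gamma



Now open a ledger for that charge, because you want to know what each mole of initiator earns before its account closes. In the red run the gain shrinks to 1 percentage point over the last 8.00 h, while 46.0 % of the free monomer still stands, so free monomer is not what is being exhausted there, and I take initiator as the limiting reagent. The first entry is the income: the last reading of the red run shows 0.427 M of monomer in chains on its 31.2 mM of initiator, which reads as 13.7 turnovers, and this is the turnover count, the moles of monomer in chains per mole of initiator charged. The second entry is the closing of chains: if each initiator starts one chain and each transfer agent closes one, then the 8.00 mM in the new flasks can close a quarter of them, and the remaining 23.2 mM must close some other way or stay open. The count is a running total, since the ochre run stands at 7.87 after 288 h and is still gaining. So my own figure for flask alpha, which is hotter than the red run with the same loading, supposes that its initiator earns the red count within 12 h, and that gives 53.4 %.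

The forecast, which says the stall of the red run looks like “initiator burnout”, names alpha as best at 50 % (range 36 % to 58 %), lower than my figure, with beta at 47 %, epsilon at 24 % and gamma at 7 %.

Flask alpha comes out best at 68.7 %, with beta at 48.6 %, epsilon at 24.4 % and gamma at 6.75 %.

    free monomer + living end → monomer in chains + living end, rate k1*[living end]*[free monomer] (k = 5.60 /M/h, Ea = 68.0 kJ/mol)
    free monomer + initiator → living end + monomer in chains (k = 4.10 /M/h, Ea = 62.0 kJ/mol)
    2 living end → dead end (k = 8.40 /M/h, Ea = 54.0 kJ/mol)
    living end + transfer agent → dead chain (kL = 5.60 /M/h, Ea = 86.0 kJ/mol)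
    (constants at 60 °C)

At 12.0 h flask alpha holds 0 % of its initiator, and its books close on 1.00 mM of living end, 6.41 mM of dead chain and 11.9 mM of dead end, each dead end having taken two living ends, which sums to 31.2 mM. The count of flask alpha is 17.6, higher than the 13.7 read from the red run. Flask gamma has earned a count of 1.73, and the same flask with 6.6 mol% of initiator earns 1.65, which puts 10.9 % in chains.

The runs come from a simulation with made-up constants; scatter was added.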